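## Analysis of the target

The target is a dimer of two 6,8-dimethoxy-7-oxygenated coumarins (2H-chromen-2-ones). Unit A is a 7-hydroxy-6,8-dimethoxycoumarin that carries an oxygen on C3, and that oxygen is the C7' oxygen of unit B, a 6,8-dimethoxycoumarin with an unsubstituted pyranone. The molecule is flat and achiral: there is no stereocentre, and no alkene geometry has to be set outside the rings. Each benzene ring carries four contiguous oxygens (O1, C8-OMe, C7-O, C6-OMe) and a single hydrogen at C5, so the two halves share one arene and differ only at the C7 oxygen and at C3. The sensitive sites are the two lactones (opened by base), the free C7 phenol of unit A (para to C4a, easily oxidised) and the C3–O–C7' aryl enol ether. That ether is the hard bond, because C3 of a coumarin is not electrophilic and the C7' oxygen is flanked by two methoxy groups; the second difficulty is telling O1 from the C7 oxygen on each ring. The plan rests on the C3=C4 and C3'=C4' alkenes: each lies between the lactone carbon C2 and the arene carbon C4a, so each pyranone opens, in thought, to a styrene on C4a and an acrylate on O1. For unit A that acrylate already carries the ether oxygen on its α-carbon, so the hindered ether is made on an open-chain acrylate and both rings close afterwards.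

## Retrosynthetic reasoning

**22 to 21 (protecting group).** The C7 phenol of unit A is masked as a methoxymethyl ether. This oxygen is the phenol oxygen of 1 and has to be protected from the first step, because the O1 oxygen is introduced through aryllithium 3. A methoxymethyl ether survives organolithium, ylide, carbodiimide and ruthenium carbene chemistry, so one group serves from step 1 to the end. A silyl ether would be at risk in the lithiation and would have to be exchanged. Removal needs only dilute acid, which the lactones and the enol ether tolerate.

**21 to 19 (C3=C4 and C3'=C4').** Both ring alkenes are cut in one operation. They are the only C=C bonds outside the benzene rings, and cutting them turns each pyranone into an ester on a single phenol oxygen. Cutting the C3–O bond instead would leave the hindered ether to be made on a finished coumarin. Cutting a lactone C–O bond would require a cis-cinnamate with the enol ether already in place. The forward reaction has to close two six-membered rings by metathesis, the second on a 1,1-disubstituted 2-aryloxyacrylate, and should pass through monocoumarin 20.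

**19 to 18 and 9 (O1–C2 ester of unit A).** This cut divides the molecule into two halves of similar size that come from one aldehyde. The aryl ester is the most base-labile bond of 19, so it is formed last among the skeletal bonds, under neutral carbodiimide activation. The forward step has to acylate a phenol flanked by a methoxy and a vinyl group.

**18 to 16, 14 and 13 (acid, acrylate ester O1'–C2', vinyl group).** The acid is unveiled from a tert-butyl ester, the acrylate is put on with 15, and the vinyl group comes from the aldehyde with 8. The order follows from reactivity. The ylide must act before any aryl ester exists. The acrylate must be in place before the acid is freed, so that the coupling partner has one acid and no free phenol. A tert-butyl ester is used because it can be removed without aqueous base; a methyl ester could not be cleaved next to the aryl acrylate.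

**13 to 10 and 11 (bond from the C7' oxygen to the acrylate α-carbon).** This is the future C3–O bond. It is formed by phenoxide chemistry on a three-carbon electrophile, by way of 12, and needs no metal. The 4-OH of 10 is para to the aldehyde and therefore the more acidic, while the 2-OH is tied up in a hydrogen bond to the carbonyl; this difference selects the oxygen.

**9 and 10 to 7 (one aldehyde for both halves).** Methylenation of 7 with 8 gives the unit A phenol 9 directly. Acid removal of the methoxymethyl group gives 10 for unit B. No separate arene synthesis is needed for the second half.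

**7 to 5 (C4a–CHO bond).** The aldehyde carbon is introduced by ortho-formylation of phenol 5 by way of salicyl alcohol 6. The position next to the hydroxyl is the only free ortho carbon, so no isomer can form.

**5 to 2 to 1 (C8a–O bond and protection).** Compound 1 already holds C6-OMe, the C7 oxygen and C8-OMe. The missing O1 oxygen is put on the carbon ortho to a methoxy group by lithiation (3), borylation (4) and oxidation. In 2 the two positions ortho to methoxy are equivalent and are the only ones next to a directing oxygen, so the regiochemistry is fixed by the substrate.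

## Alternatives that were turned down

**Alternative 1:** The benzene ring of unit A is cut at C7–C8 and C4a–C5 and assembled from a four-carbon dinucleophile and a three-carbon dielectrophile. In the forward sense the bis(silyl enol ether) A1 is acylated at its terminal carbon by the acid chloride A2. The resulting 3,5-dioxo ester then cyclises by attack of its C2 carbon on the β-methoxy enone carbon, with loss of that methoxy group, to give the benzoate A3.
- For it: all four oxygens and the carboxyl carbon are placed by the connectivity of acyclic pieces, with no aromatic substitution and no organolithium. On that point it is as clean as the route chosen here.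
- Against it: it builds the one part of the target that is cheap to reach, since the arene of A3 has the same pattern as 10, which is four steps from 1. After A3 the ester still has to be brought to the aldehyde level, the 2-OH and 4-OH have to be told apart (the same problem as in 10), and the ether and both pyranones are untouched. The acylation can also go on oxygen, and the triketo ester can close through oxygen to a 4-pyranone.
- Comparison: the chosen strategy takes the arene from 1 and spends its key step on the two rings and the ether oxygen, which are the real difficulties.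

**Alternative 2:** The benzene ring of unit B is cut at C5'–C6' and traced back to a cyclobutenone. Heating the cyclobutenone A4 opens it to a dienylketene, and 6π electrocyclisation followed by tautomerisation gives the phenol A5, in which unit A is already attached through its C3 oxygen.
- For it: the hindered C3–O–C7' ether is made early by addition–elimination on a squaric ester, at an activated sp2 carbon. That is arguably a more secure way to form this bond than the alkylation 10 to 13, where the regiochemistry on the three-carbon unit has to be controlled. The ring also arises fully substituted.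
- Against it: a complete 3-hydroxycoumarin of unit A is needed first, so the tetraoxygenated arene still has to be made by the chemistry used here. The alkenyllithium that leads to A4 must choose between two different carbonyl groups and must spare the lactone. A5 still needs methylation at C6', acetal hydrolysis, removal of two protecting groups (one by hydrogenolysis next to two coumarin alkenes) and construction of the unit B pyranone.
- Comparison: the chosen route offers a common intermediate for both arenes and closes both pyranones in one redox-neutral step, in well under the fifteen or more steps this alternative would take.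

**Alternative 3:** The O1–C8a bond of unit A is cut at the dihydrocoumarin level. Anodic oxidation of the phenolic acid A6 gives a phenoxonium ion that the carboxylate captures at C4a to form the spirolactone A7. Acid then moves the acyloxy group to C8a and the ring rearomatises to the racemic dihydrocoumarin A8; its one stereocentre is lost on dehydrogenation.
- For it: unit A starts from a simple para-substituted 2,6-dimethoxyphenol that lacks O1, because the key step introduces that oxygen. Here it is stronger than the chosen route, which needs lithiation and oxidation. The ether is made by plain displacement on an α-halo ester, and the C7 phenol needs no protecting group.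
- Against it: an α-aryloxy carboxylic acid is prone to oxidative decarboxylation at the anode. A7 carries two methoxy enol ethers that the acid needed for the shift can hydrolyse, and the benzylic carbon can migrate in place of the acyloxy group. A8 must still be dehydrogenated on a phenol-rich compound, and unit B has to be made separately.
- Comparison: the step count is no lower, and the chosen strategy offers two ring closures at the correct oxidation level with no competing migration.

Key step: step 11

## Route

Assumption: tert-butyl 2,3-dibromopropanoate (11) is taken to be a catalogue reagent.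

Step 1
Reactants: 1 syringol (2,6-dimethoxyphenol)
Product: 2 1,3-dimethoxy-2-(methoxymethoxy)benzene
Conditions: NaH, MOMCl, THF/DMF, 0 °C to rt
Reagents that add atoms: chloromethyl methyl ether, COCCl
Why: O-alkylation of the sodium phenoxide with a reactive α-chloro ether (Williamson type); the methoxymethyl ether withstands the organolithium, base and ylide steps that follow and is removed by acid.

Step 2
Reactants: 2 1,3-dimethoxy-2-(methoxymethoxy)benzene
Product: 5 2,4-dimethoxy-3-(methoxymethoxy)phenol, via aryllithium 3 (not isolated), via dimethyl arylboronate 4 (not isolated)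
Conditions: n-BuLi, TMEDA, THF, 0 °C to rt; B(OMe)3, −78 °C to rt; 30% H2O2, aq. NaOH, 0 °C
Reagents that add atoms: hydrogen peroxide, OO
Why: Directed ortho-metalation: the only ring carbons next to a coordinating oxygen are the two equivalent positions ortho to methoxy, so only 3 can form. Borylation to 4 and peroxide oxidation (aryl shift from boron to oxygen) then place the future O1 oxygen on that carbon.

Step 3
Reactants: 5 2,4-dimethoxy-3-(methoxymethoxy)phenol
Product: 7 2-hydroxy-3,5-dimethoxy-4-(methoxymethoxy)benzaldehyde, via salicyl alcohol 6 (not isolated)
Conditions: MgCl2, Et3N, (CH2O)n, THF, reflux; cold 5% citric acid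
Reagents that add atoms: formaldehyde (as paraformaldehyde), C=O
Why: Casnati–Skattebøl ortho-formylation: the magnesium phenoxide delivers formaldehyde to the ortho carbon through a chelate, and 6 is oxidised by hydride transfer to a second formaldehyde. Only one ortho position is free, so a single aldehyde can form.

Step 4
Reactants: 7 2-hydroxy-3,5-dimethoxy-4-(methoxymethoxy)benzaldehyde; 8 methyltriphenylphosphonium bromide
Product: 9 6-ethenyl-2,4-dimethoxy-3-(methoxymethoxy)phenol
Conditions: 8 (2.5 equiv), KOtBu (2.4 equiv), THF, 0 °C; then 7, 0 °C to rt
Reagents that add atoms: none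
Why: Wittig methylenation with excess ylide: one equivalent forms the phenoxide and the rest converts the aldehyde into the styrene, as is routine for unprotected 2-hydroxybenzaldehydes.

Step 5
Reactants: 7 2-hydroxy-3,5-dimethoxy-4-(methoxymethoxy)benzaldehyde
Product: 10 2,4-dihydroxy-3,5-dimethoxybenzaldehyde
Conditions: HCl (2 M in MeOH), 40 °C; aqueous work-up
Reagents that add atoms: none
Why: Acid-catalysed acetal exchange removes the methoxymethyl group as dimethoxymethane, so no free formaldehyde can attack the electron-rich ring. Any dimethyl acetal of the aldehyde reverts on aqueous work-up.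

Step 6
Reactants: 10 2,4-dihydroxy-3,5-dimethoxybenzaldehyde; 11 tert-butyl 2,3-dibromopropanoate (racemic)
Product: 13 tert-butyl 2-(4-formyl-3-hydroxy-2,6-dimethoxyphenoxy)prop-2-enoate, via tert-butyl 2-bromoacrylate 12 (not isolated)
Conditions: 11 (1.05 equiv), K2CO3 (2.2 equiv), acetone, 55 °C
Reagents that add atoms: none
Why: O-vinylation of a phenol with a 2,3-dibromopropanoate: carbonate eliminates HBr from 11 to give 12, and phenoxide attack, bromide displacement at the α-carbon and E1cB loss of the β-leaving group leave the aryloxy group on C2 of the acrylate. Only the 4-OH reacts, because it is para to the aldehyde and the more acidic, while the 2-OH is held in a hydrogen bond to the carbonyl.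

Step 7
Reactants: 13 tert-butyl 2-(4-formyl-3-hydroxy-2,6-dimethoxyphenoxy)prop-2-enoate; 8 methyltriphenylphosphonium bromide
Product: 14 tert-butyl 2-(4-ethenyl-3-hydroxy-2,6-dimethoxyphenoxy)prop-2-enoate
Conditions: 8 (2.5 equiv), KOtBu (2.4 equiv), THF, 0 °C; then 13, 0 °C to rt
Reagents that add atoms: none
Why: Wittig methylenation as in step 4. The aldehyde is the most electrophilic site, the tert-butyl ester is too hindered to acylate the ylide, and the 2-aryloxyacrylate is a poor Michael acceptor because the α-oxygen donates into the alkene.

Step 8
Reactants: 14 tert-butyl 2-(4-ethenyl-3-hydroxy-2,6-dimethoxyphenoxy)prop-2-enoate; 15 acryloyl chloride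
Product: 16 tert-butyl 2-[4-ethenyl-2,6-dimethoxy-3-(prop-2-enoyloxy)phenoxy]prop-2-enoate
Conditions: 15 (1.3 equiv), Et3N, CH2Cl2, −20 to 0 °C
Reagents that add atoms: none
Why: Standard O-acylation of a phenol with an acid chloride and a tertiary amine; the phenol is the only nucleophilic site, and the low temperature limits amine addition to the acrylate.

Step 9
Reactants: 16 tert-butyl 2-[4-ethenyl-2,6-dimethoxy-3-(prop-2-enoyloxy)phenoxy]prop-2-enoate
Product: 18 2-[4-ethenyl-2,6-dimethoxy-3-(prop-2-enoyloxy)phenoxy]prop-2-enoic acid, via trimethylsilyl ester 17 (not isolated)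
Conditions: TMSOTf, 2,6-lutidine, CH2Cl2, 0 °C; then pH 4 aqueous buffer
Reagents that add atoms: none
Why: Silyl triflate cleavage of a tert-butyl ester: silylation of the carbonyl oxygen releases the tert-butyl cation, which the lutidine deprotonates to isobutene, and 17 hydrolyses on work-up. The buffered, non-protic medium avoids acid addition to the styrene and spares the aryl acrylate, which aqueous base would cleave.

Step 10
Reactants: 18 2-[4-ethenyl-2,6-dimethoxy-3-(prop-2-enoyloxy)phenoxy]prop-2-enoic acid; 9 6-ethenyl-2,4-dimethoxy-3-(methoxymethoxy)phenol
Product: 19 6-ethenyl-2,4-dimethoxy-3-(methoxymethoxy)phenyl 2-[4-ethenyl-2,6-dimethoxy-3-(prop-2-enoyloxy)phenoxy]prop-2-enoate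
Conditions: DIC, DMAP (cat.), CH2Cl2, 0 °C to rt
Reagents that add atoms: none
Why: Steglich esterification: the carbodiimide activates the acid as its O-acylisourea and DMAP relays the acyl group to the phenol, the only nucleophile present. The neutral conditions preserve the aryl acrylate and both styrenes.

Step 11
Reactants: 19 6-ethenyl-2,4-dimethoxy-3-(methoxymethoxy)phenyl 2-[4-ethenyl-2,6-dimethoxy-3-(prop-2-enoyloxy)phenoxy]prop-2-enoate
Product: 21 3-[(6,8-dimethoxy-2-oxo-2H-chromen-7-yl)oxy]-6,8-dimethoxy-7-(methoxymethoxy)-2H-chromen-2-one, via monocoumarin 20 (not isolated)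
Conditions: (H2IMes)Cl2Ru=CH(C6H4-2-OiPr) (second-generation Hoveyda–Grubbs catalyst, 10 mol% in two portions), toluene (2 mM), 80 °C then 110 °C, argon sparge
Reagents that add atoms: none
Why: The catalyst initiates on the two terminal styrenes, the most accessible and electron-rich alkenes, giving ruthenium benzylidenes on C4 and C4'; each adds by [2+2] cycloaddition to the acrylate C=C held on the neighbouring phenol oxygen, and cycloreversion of the ruthenacyclobutane releases the ring alkene and Ru=CH2, which passes its methylene on as ethene. The closest known reactions are ring-closing metathesis of 2-vinylphenyl acrylates and methacrylates to coumarins and of 2-alkoxyacrylates to cyclic enol-ether esters; here the two are run in one flask. Unit B closes first, at 80 °C, because its acrylate is monosubstituted: the ring O1'–C2'–C3'–C4'–C4a'–C8a' forms as a six-membered closure with the new C3'=C4' bond inside it, and monocoumarin 20 results. Unit A closes at 110 °C on the 1,1-disubstituted 2-aryloxyacrylate, again a six-membered closure, and gives the trisubstituted C3=C4 alkene that bears the ether oxygen. No stereocentre is formed, and both alkenes are cis because they lie in six-membered rings. The step needs each benzylidene to pair with the acrylate on its own ring: these are the only pairings that give six-membered rings, the crossed ones would need a thirteen-membered ring or a bridge across the para positions of unit B, and 2 mM dilution disfavours intermolecular metathesis. Escape of ethene in the argon stream and the gain of two conjugated 2-pyranones make the closures irreversible, and the coumarin alkenes are too hindered and electron-poor to re-enter the cycle.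

Step 12
Reactants: 21 3-[(6,8-dimethoxy-2-oxo-2H-chromen-7-yl)oxy]-6,8-dimethoxy-7-(methoxymethoxy)-2H-chromen-2-one
Product: 22 3-[(6,8-dimethoxy-2-oxo-2H-chromen-7-yl)oxy]-7-hydroxy-6,8-dimethoxy-2H-chromen-2-one (CNP0278842.0)
Conditions: HCl (2 M in MeOH), CH2Cl2, 40 °C
Reagents that add atoms: none
Why: Acid-catalysed cleavage of the aryl methoxymethyl ether by acetal exchange with methanol. The methyl ethers and the α-aryloxy enoate are stable to dilute acid (protonation at C4 would put a cation next to the carbonyl), and a lactone opened by methanol would re-close because the cinnamate is held cis.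

## Compound list

1 | syringol (2,6-dimethoxyphenol) | COc1cccc(OC)c1O | starting material
2 | 1,3-dimethoxy-2-(methoxymethoxy)benzene | COCOc1c(OC)cccc1OC | intermediate
3 | [2,4-dimethoxy-3-(methoxymethoxy)phenyl]lithium | [Li]c1ccc(OC)c(OCOC)c1OC | intermediate, not isolated
4 | dimethyl [2,4-dimethoxy-3-(methoxymethoxy)phenyl]boronate | COB(OC)c1ccc(OC)c(OCOC)c1OC | intermediate, not isolated
5 | 2,4-dimethoxy-3-(methoxymethoxy)phenol | COCOc1c(OC)ccc(O)c1OC | intermediate
6 | 2-(hydroxymethyl)-4,6-dimethoxy-5-(methoxymethoxy)phenol (present as its magnesium salt) | OCc1cc(OC)c(OCOC)c(OC)c1O | intermediate, not isolated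
7 | 2-hydroxy-3,5-dimethoxy-4-(methoxymethoxy)benzaldehyde | COCOc1c(OC)cc(C=O)c(O)c1OC | intermediate
8 | methyltriphenylphosphonium bromide | C[P+](c1ccccc1)(c1ccccc1)c1ccccc1.[Br-] | starting material
9 | 6-ethenyl-2,4-dimethoxy-3-(methoxymethoxy)phenol | C=Cc1cc(OC)c(OCOC)c(OC)c1O | intermediate
10 | 2,4-dihydroxy-3,5-dimethoxybenzaldehyde | COc1cc(C=O)c(O)c(OC)c1O | intermediate
11 | tert-butyl 2,3-dibromopropanoate (racemic) | CC(C)(C)OC(=O)C(Br)CBr | starting material
12 | tert-butyl 2-bromoprop-2-enoate | C=C(Br)C(=O)OC(C)(C)C | intermediate, not isolated
13 | tert-butyl 2-(4-formyl-3-hydroxy-2,6-dimethoxyphenoxy)prop-2-enoate | C=C(Oc1c(OC)cc(C=O)c(O)c1OC)C(=O)OC(C)(C)C | intermediate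
14 | tert-butyl 2-(4-ethenyl-3-hydroxy-2,6-dimethoxyphenoxy)prop-2-enoate | C=Cc1cc(OC)c(OC(=C)C(=O)OC(C)(C)C)c(OC)c1O | intermediate
15 | acryloyl chloride (prop-2-enoyl chloride) | C=CC(Cl)=O | starting material
16 | tert-butyl 2-[4-ethenyl-2,6-dimethoxy-3-(prop-2-enoyloxy)phenoxy]prop-2-enoate | C=CC(=O)Oc1c(C=C)cc(OC)c(OC(=C)C(=O)OC(C)(C)C)c1OC | intermediate
17 | trimethylsilyl 2-[4-ethenyl-2,6-dimethoxy-3-(prop-2-enoyloxy)phenoxy]prop-2-enoate | C=CC(=O)Oc1c(C=C)cc(OC)c(OC(=C)C(=O)O[Si](C)(C)C)c1OC | intermediate, not isolated
18 | 2-[4-ethenyl-2,6-dimethoxy-3-(prop-2-enoyloxy)phenoxy]prop-2-enoic acid | C=CC(=O)Oc1c(C=C)cc(OC)c(OC(=C)C(O)=O)c1OC | intermediate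
19 | 6-ethenyl-2,4-dimethoxy-3-(methoxymethoxy)phenyl 2-[4-ethenyl-2,6-dimethoxy-3-(prop-2-enoyloxy)phenoxy]prop-2-enoate | C=CC(=O)Oc1c(C=C)cc(OC)c(OC(=C)C(=O)Oc2c(C=C)cc(OC)c(OCOC)c2OC)c1OC | intermediate
20 | 6-ethenyl-2,4-dimethoxy-3-(methoxymethoxy)phenyl 2-[(6,8-dimethoxy-2-oxo-2H-chromen-7-yl)oxy]prop-2-enoate | C=Cc1cc(OC)c(OCOC)c(OC)c1OC(=O)C(=C)Oc1c(OC)cc2ccc(=O)oc2c1OC | intermediate, not isolated
21 | 3-[(6,8-dimethoxy-2-oxo-2H-chromen-7-yl)oxy]-6,8-dimethoxy-7-(methoxymethoxy)-2H-chromen-2-one | COCOc1c(OC)cc2cc(Oc3c(OC)cc4ccc(=O)oc4c3OC)c(=O)oc2c1OC | intermediate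
22 | 3-[(6,8-dimethoxy-2-oxo-2H-chromen-7-yl)oxy]-7-hydroxy-6,8-dimethoxy-2H-chromen-2-one | COc1cc2cc(Oc3c(OC)cc4ccc(=O)oc4c3OC)c(=O)oc2c(OC)c1O | target

## Step count and least certain steps

Total: 12 steps. Longest linear sequence: 11 steps (1, 2, 3, 5, 6, 7, 8, 9, 10, 11, 12). The unit A branch (1, 2, 3, 4) joins at step 10.

**Step 11 (key step).** The second closure may stall at 20. The ruthenium methylidene can decompose at the temperature that the 1,1-disubstituted donor–acceptor alkene needs. Reaction of the carbene with the enol-ether alkene in the wrong sense can also give an unreactive heteroatom-stabilised carbene. Intermolecular metathesis of the styrenes to stilbene oligomers is the other likely loss. The fallback gives up metathesis and uses the classical condensation route to 3-aryloxycoumarins; it sets out from 10 and 7 and returns at 21. Heating 10 with ethyl (triphenylphosphoranylidene)acetate in N,N-diethylaniline should give, by olefination and lactonisation, 7-hydroxy-6,8-dimethoxy-2H-chromen-2-one F1. O-Alkylation with tert-butyl bromoacetate and K2CO3 would give tert-butyl 2-[(6,8-dimethoxy-2-oxo-2H-chromen-7-yl)oxy]acetate F2, and trifluoroacetic acid would free 2-[(6,8-dimethoxy-2-oxo-2H-chromen-7-yl)oxy]acetic acid F3. Heating F3 with 7 and dicyclohexylcarbodiimide in DMSO should form 6-formyl-2,4-dimethoxy-3-(methoxymethoxy)phenyl 2-[(6,8-dimethoxy-2-oxo-2H-chromen-7-yl)oxy]acetate F4, which closes by intramolecular Knoevenagel condensation to 21.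

**Step 6.** Alkylation may go through the chelated 2-OH or on both oxygens. The salicylaldehyde may close onto 12 by oxa-Michael addition and aldol condensation to a chromene. The reaction may also stop at the β-aryloxy isomer if displacement at the α-carbon by the hindered phenoxide is slow. The fallback sets out from 10 and returns at 13. O–H insertion of the carbene from tert-butyl diazo(diethoxyphosphoryl)acetate, catalysed by Rh2(OAc)4, at the non-chelated 4-OH would give tert-butyl 2-(diethoxyphosphoryl)-2-(4-formyl-3-hydroxy-2,6-dimethoxyphenoxy)acetate F5. Horner–Wadsworth–Emmons methylenation of F5 with aqueous formaldehyde and K2CO3 then gives 13 with the oxygen fixed on C2.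

**Step 7.** Conjugate addition of the ylide or of tert-butoxide to the 2-aryloxyacrylate may compete with olefination of the phenoxide-deactivated aldehyde. The fallback sets out from 13 and returns at 14: Takai–Lombardo methylenation (Zn, CH2Br2, TiCl4, THF) uses a non-basic gem-dimetallic reagent that attacks aldehydes but not esters or acrylates. This fallback makes no new compound.

**Step 9.** The tert-butyl cation or adventitious triflic acid may start cationic oligomerisation of the styrene, and the aryl acrylate may hydrolyse on work-up. The fallback changes the order so that no acid meets a styrene; it sets out from 13 and returns at 18. Trifluoroacetic acid on 13 would give 2-(4-formyl-3-hydroxy-2,6-dimethoxyphenoxy)prop-2-enoic acid F6. Wittig methylenation of its dianion with excess ylide from 8 would give 2-(4-ethenyl-3-hydroxy-2,6-dimethoxyphenoxy)prop-2-enoic acid F7. Excess 15 with Et3N would acylate both the phenol and the carboxylate to give 2-[4-ethenyl-2,6-dimethoxy-3-(prop-2-enoyloxy)phenoxy]prop-2-enoic prop-2-enoic anhydride F8, whose anhydride alone is hydrolysed by aqueous pyridine to 18.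

**Step 10.** Acyl transfer to the doubly ortho-substituted phenol may be slower than rearrangement of the O-acylisourea to an N-acylurea, and DMAP may shuttle the acryloyl group from unit B to 9. The fallback sets out from 18 and 9 and returns at 19. 1-Chloro-N,N,2-trimethylprop-1-en-1-amine would convert 18 under neutral conditions into 2-[4-ethenyl-2,6-dimethoxy-3-(prop-2-enoyloxy)phenoxy]prop-2-enoyl chloride F9. F9 is then added at −78 °C to the sodium phenoxide of 9 (from NaH in THF), so that no nucleophilic catalyst is needed.

## Further compounds

F1 | step 11 | 7-hydroxy-6,8-dimethoxy-2H-chromen-2-one | COc1cc2ccc(=O)oc2c(OC)c1O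
F2 | step 11 | tert-butyl 2-[(6,8-dimethoxy-2-oxo-2H-chromen-7-yl)oxy]acetate | COc1cc2ccc(=O)oc2c(OC)c1OCC(=O)OC(C)(C)C
F3 | step 11 | 2-[(6,8-dimethoxy-2-oxo-2H-chromen-7-yl)oxy]acetic acid | COc1cc2ccc(=O)oc2c(OC)c1OCC(O)=O
F4 | step 11 | 6-formyl-2,4-dimethoxy-3-(methoxymethoxy)phenyl 2-[(6,8-dimethoxy-2-oxo-2H-chromen-7-yl)oxy]acetate | COCOc1c(OC)cc(C=O)c(OC(=O)COc2c(OC)cc3ccc(=O)oc3c2OC)c1OC
F5 | step 6 | tert-butyl 2-(diethoxyphosphoryl)-2-(4-formyl-3-hydroxy-2,6-dimethoxyphenoxy)acetate (racemic) | CCOP(=O)(OCC)C(Oc1c(OC)cc(C=O)c(O)c1OC)C(=O)OC(C)(C)C
F0 | step 7 | none | none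
F6 | step 9 | 2-(4-formyl-3-hydroxy-2,6-dimethoxyphenoxy)prop-2-enoic acid | C=C(Oc1c(OC)cc(C=O)c(O)c1OC)C(O)=O
F7 | step 9 | 2-(4-ethenyl-3-hydroxy-2,6-dimethoxyphenoxy)prop-2-enoic acid | C=Cc1cc(OC)c(OC(=C)C(O)=O)c(OC)c1O
F8 | step 9 | 2-[4-ethenyl-2,6-dimethoxy-3-(prop-2-enoyloxy)phenoxy]prop-2-enoic prop-2-enoic anhydride | C=CC(=O)OC(=O)C(=C)Oc1c(OC)cc(C=C)c(OC(=O)C=C)c1OC
F9 | step 10 | 2-[4-ethenyl-2,6-dimethoxy-3-(prop-2-enoyloxy)phenoxy]prop-2-enoyl chloride | C=CC(=O)Oc1c(C=C)cc(OC)c(OC(=C)C(Cl)=O)c1OC
A1 | alternative 1 | 1,4-dimethoxy-1,3-bis(trimethylsilyloxy)buta-1,3-diene (mixture of alkene isomers) | COC=C(O[Si](C)(C)C)C=C(OC)O[Si](C)(C)C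
A2 | alternative 1 | 2,3-dimethoxyprop-2-enoyl chloride | COC=C(OC)C(Cl)=O
A3 | alternative 1 | methyl 2,4-dihydroxy-3,5-dimethoxybenzoate | COC(=O)c1cc(OC)c(O)c(OC)c1O
A4 | alternative 2 | 7-(benzyloxy)-3-{[3-(3,3-diethoxyprop-1-en-2-yl)-2-methoxy-3-(methoxymethoxy)-4-oxocyclobut-1-en-1-yl]oxy}-6,8-dimethoxy-2H-chromen-2-one (racemic) | O=C1C(Oc2cc3cc(OC)c(OCc4ccccc4)c(OC)c3oc2=O)=C(OC)C1(OCOC)C(=C)C(OCC)OCC
A5 | alternative 2 | 2-[(7-benzyloxy-6,8-dimethoxy-2-oxo-2H-chromen-3-yl)oxy]-5-(diethoxymethyl)-3-methoxy-4-(methoxymethoxy)phenol | Oc1cc(C(OCC)OCC)c(OCOC)c(OC)c1Oc1cc2cc(OC)c(OCc3ccccc3)c(OC)c2oc1=O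
A6 | alternative 3 | 2-[(6,8-dimethoxy-2-oxo-2H-chromen-7-yl)oxy]-3-(4-hydroxy-3,5-dimethoxyphenyl)propanoic acid (racemic) | COc1cc(CC(Oc2c(OC)cc3ccc(=O)oc3c2OC)C(O)=O)cc(OC)c1O
A7 | alternative 3 | 3-[(6,8-dimethoxy-2-oxo-2H-chromen-7-yl)oxy]-7,9-dimethoxy-1-oxaspiro[4.5]deca-6,9-diene-2,8-dione (racemic) | COC1=CC2(CC(Oc3c(OC)cc4ccc(=O)oc4c3OC)C(=O)O2)C=C(OC)C1=O
A8 | alternative 3 | 3-[(6,8-dimethoxy-2-oxo-2H-chromen-7-yl)oxy]-7-hydroxy-6,8-dimethoxy-3,4-dihydro-2H-chromen-2-one (racemic) | COc1cc2CC(Oc3c(OC)cc4ccc(=O)oc4c3OC)C(=O)Oc2c(OC)c1O
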